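The plan grows the phenolic ring of unit C (the terminal naphthol attached through its C4) directly on unit B, which removes any cross-coupling at the B–C axis. In unit C the oxygen on C1 lies peri to the C8 methoxy group and para to the aryl-bearing C4. 3-Methoxybenzyne supplies C4a, C8a and C5–C8, a 2-silyloxyfuran supplies C1–C4, and their donor and acceptor termini are matched. A single aryne Diels–Alder addition with opening of the oxygen bridge makes C1–C8a and C4–C4a and closes that ring. The precursor is a 2-(triisopropylsilyloxy)furan bearing at C5 a 1-benzyloxy-4-bromo-8-methoxynaphthalen-2-yl group, whose bromide later accepts unit A.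

Key step: step 8

Labels: unit A is the terminal naphthol bonded through C2. Unit B is the central naphthol substituted at C2 and C4. Unit C is the terminal naphthol bonded through C4. Each unit is numbered as an 8-methoxynaphthalen-1-ol.

Assumption: the target SMILES carries no stereodescriptor. Each biaryl axis is flanked by only one ortho oxygen substituent and a peri hydrogen, so the axes are treated as not configurationally fixed and no axial control is attempted.

Step 1
Reactants: 1 naphthalene-1,8-diol
Product: 2 8-methoxynaphthalen-1-ol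
Conditions: MeI (1.05 equiv), K2CO3, acetone, reflux
Reagents that add atoms: iodomethane, CI
Why: The Williamson ether synthesis should stop at the monoether because the remaining hydroxyl is hydrogen-bonded to the new peri methoxy oxygen and is much less acidic than the first one.

Step 2
Reactants: 2 8-methoxynaphthalen-1-ol
Product: 3 4-bromo-8-methoxynaphthalen-1-ol
Conditions: NBS (1.0 equiv), MeCN, −20 to 0 °C, dark
Reagents that add atoms: N-bromosuccinimide, O=C1CCC(=O)N1Br
Why: Electrophilic aromatic bromination is steered by the free hydroxyl, the stronger donor, to its para position C4 in polar MeCN (2-methoxyphenol behaves the same way), and it is run before any acyl group deactivates this ring so that C5 of the methoxy ring cannot compete.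

Step 3
Reactants: 3 4-bromo-8-methoxynaphthalen-1-ol
Product: 4 4-bromo-1-hydroxy-8-methoxynaphthalene-2-carbaldehyde
Conditions: MgCl2, Et3N, (CH2O)n, MeCN, reflux; aq. HCl work-up
Reagents that add atoms: paraformaldehyde (as formaldehyde), C=O
Why: In the Casnati–Skattebøl ortho-formylation the magnesium naphtholate binds formaldehyde and delivers it through a six-membered array to C2, the only free ortho carbon, and a second formaldehyde accepts hydride to give the aldehyde, all without a strong Lewis acid that could cleave the peri methyl ether or move the bromine.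

Step 4
Reactants: 4 4-bromo-1-hydroxy-8-methoxynaphthalene-2-carbaldehyde
Product: 5 1-(benzyloxy)-4-bromo-8-methoxynaphthalene-2-carbaldehyde
Conditions: BnBr, K2CO3, DMF, 60 °C
Reagents that add atoms: benzyl bromide, BrCc1ccccc1
Why: Williamson benzylation of the chelated naphthol needs only mild heating with carbonate in DMF and leaves the aldehyde and the bromide untouched.

Step 5
Reactants: 5 1-(benzyloxy)-4-bromo-8-methoxynaphthalene-2-carbaldehyde; 6 ethyl propiolate
Product: 8 ethyl 4-[1-(benzyloxy)-4-bromo-8-methoxynaphthalen-2-yl]-4-hydroxybut-2-ynoate (racemic), via ethyl 3-lithiopropiolate 7 (not isolated)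
Conditions: 6, LiN(SiMe3)2, THF, −78 °C; then 5; AcOH quench at −78 °C
Reagents that add atoms: none
Why: This is a 1,2-addition of a lithium acetylide to an aromatic aldehyde in which the silylamide base does not exchange the aryl bromide, and the new carbinol centre forms racemic, which is irrelevant because step 7 flattens it.

Step 6
Reactants: 8 ethyl 4-[1-(benzyloxy)-4-bromo-8-methoxynaphthalen-2-yl]-4-hydroxybut-2-ynoate
Product: 10 5-[1-(benzyloxy)-4-bromo-8-methoxynaphthalen-2-yl]furan-2(5H)-one (racemic), via ethyl (Z)-hydroxyenoate 9 (not isolated)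
Conditions: H2 (1 atm), Pd/CaCO3 poisoned with Pb(OAc)2, quinoline, EtOAc, rt; then PPTS (cat.), CH2Cl2, rt
Reagents that add atoms: none
Why: Lindlar semihydrogenation gives the Z-enoate, whose hydroxyl and ester are held cis and lactonise with loss of ethanol, while the poisoned palladium leaves the aryl bromide and the benzyl ether alone.

Step 7
Reactants: 10 5-[1-(benzyloxy)-4-bromo-8-methoxynaphthalen-2-yl]furan-2(5H)-one
Product: 11 {[5-(1-(benzyloxy)-4-bromo-8-methoxynaphthalen-2-yl)furan-2-yl]oxy}tri(propan-2-yl)silane
Conditions: iPr3SiOTf, Et3N, CH2Cl2, 0 °C; filtration through Et3N-deactivated silica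
Reagents that add atoms: triisopropylsilyl trifluoromethanesulfonate, CC(C)[Si](C(C)C)(C(C)C)OS(=O)(=O)C(F)(F)F
Why: Soft enolisation of a butenolide with a silyl triflate and a tertiary amine removes the C5–H, which is both benzylic and vinylogously acidic, and gives the aromatic 2-silyloxyfuran, the bulky triisopropylsilyl group being chosen because it withstands fluoride longer than smaller silyl groups.

Step 8
Reactants: 11 {[5-(1-(benzyloxy)-4-bromo-8-methoxynaphthalen-2-yl)furan-2-yl]oxy}tri(propan-2-yl)silane; 12 3-methoxy-2-(trimethylsilyl)phenyl trifluoromethanesulfonate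
Product: 15 4-[1-(benzyloxy)-4-bromo-8-methoxynaphthalen-2-yl]-4-hydroxy-8-methoxynaphthalen-1(4H)-one (racemic), via 3-methoxybenzyne 13 (not isolated), via oxa-bridged silyl ketal 14 (not isolated)
Conditions: 12 (1.5 equiv, slow addition), CsF, MeCN, rt; then Bu4NF, AcOH, THF, 0 °C
Reagents that add atoms: none
Why: CsF attacks the trimethylsilyl group of 12 and triflate departs to release 3-methoxybenzyne 13, which adds suprafacially across C2 and C5 of the electron-rich furan 11 in a concerted but asynchronous [4+2] process. The closest known reaction type is the regioselective aryne Diels–Alder reaction of 3-alkoxybenzynes with 2-alkoxy- and 2-silyloxyfurans. The one new ring, the six-membered carbocycle C1–C4/C4a/C8a of unit C, is closed by intermolecular cycloaddition that forms C4–C4a slightly ahead of C1–C8a and gives the 1,4-epoxy-bridged silyl ketal 14. The selectivity needed is orientational, since the future carbonyl carbon must bond to the aryne carbon next to the methoxy group: the methoxy group polarises and distorts the aryne so that the carbon meta to it is the electrophilic one, the furan is most nucleophilic at C5 as the terminus of a vinylogous silyl ketene acetal, and the bulky naphthyl group on C5 also prefers the unhindered end, so electronic and steric demands agree. Buffered Bu4NF then removes the triisopropylsilyl group, which is bulky enough to outlast CsF while aryne is present and so prevents early loss of the diene and arylation of the C4 oxygen, and the resulting hemiketal alkoxide breaks the C1–O bridge bond to give the C1 ketone and the C4 tertiary alcohol. C4 is the only stereocentre formed, nothing controls it and it arises racemic, which is harmless because step 9 removes it.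

Step 9
Reactants: 15 4-[1-(benzyloxy)-4-bromo-8-methoxynaphthalen-2-yl]-4-hydroxy-8-methoxynaphthalen-1(4H)-one
Product: 16 4-[1-(benzyloxy)-4-bromo-8-methoxynaphthalen-2-yl]-8-methoxynaphthalen-1-ol
Conditions: Zn dust, AcOH, THF, rt
Reagents that add atoms: none
Why: In this reductive aromatisation of a p-quinol, zinc transfers two electrons to the enone, the C4 hydroxyl leaves as water and the product tautomerises to the naphthol, whereas the aryl bromide and the benzyl ether are inert to zinc in acetic acid at room temperature.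

Step 10
Reactants: 2 8-methoxynaphthalen-1-ol
Product: 17 2-bromo-8-methoxynaphthalen-1-ol
Conditions: NBS (1.0 equiv, slow addition), iPr2NH (10 mol%), CH2Cl2, 0 °C
Reagents that add atoms: N-bromosuccinimide, O=C1CCC(=O)N1Br
Why: In the amine-catalysed ortho-bromination of phenols, the N-bromoamine formed in low concentration associates with the hydroxyl in the non-polar medium and hands bromine to the adjacent carbon C2, as it does with naphthalen-1-ol.

Step 11
Reactants: 17 2-bromo-8-methoxynaphthalen-1-ol
Product: 18 1-(benzyloxy)-2-bromo-8-methoxynaphthalene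
Conditions: BnBr, K2CO3, DMF, 50 °C
Reagents that add atoms: benzyl bromide, BrCc1ccccc1
Why: This is a plain Williamson benzylation of a naphthol in which no other group can react.

Step 12
Reactants: 18 1-(benzyloxy)-2-bromo-8-methoxynaphthalene
Product: 19 2-[1-(benzyloxy)-8-methoxynaphthalen-2-yl]-4,4,5,5-tetramethyl-1,3,2-dioxaborolane
Conditions: B2pin2, Pd(dppf)Cl2 (cat.), KOAc, 1,4-dioxane, 90 °C
Reagents that add atoms: bis(pinacolato)diboron, CC1(C)OB(OC1(C)C)B1OC(C)(C)C(C)(C)O1
Why: Miyaura borylation of an aryl bromide with acetate as a weak base avoids both homocoupling and the benzylic metalation that an organolithium route would risk.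

Step 13
Reactants: 16 4-[1-(benzyloxy)-4-bromo-8-methoxynaphthalen-2-yl]-8-methoxynaphthalen-1-ol; 19 2-[1-(benzyloxy)-8-methoxynaphthalen-2-yl]-4,4,5,5-tetramethyl-1,3,2-dioxaborolane
Product: 20 4-{1-(benzyloxy)-4-[1-(benzyloxy)-8-methoxynaphthalen-2-yl]-8-methoxynaphthalen-2-yl}-8-methoxynaphthalen-1-ol
Conditions: Pd(OAc)2 (cat.), SPhos, K3PO4, toluene/H2O, 90 °C, degassed
Reagents that add atoms: none
Why: In this Suzuki–Miyaura coupling the bulky electron-rich biarylphosphine copes with the peri-hindered C4 bromide and the ortho-alkoxy boronate, and the hydrogen-bonded hydroxyl of unit C is tolerated under phosphate base, so no extra protection step is spent.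

Step 14
Reactants: 20 4-{1-(benzyloxy)-4-[1-(benzyloxy)-8-methoxynaphthalen-2-yl]-8-methoxynaphthalen-2-yl}-8-methoxynaphthalen-1-ol
Product: 21 2-(4-hydroxy-5-methoxynaphthalen-1-yl)-4-(1-hydroxy-8-methoxynaphthalen-2-yl)-8-methoxynaphthalen-1-ol (CNP0493720.0)
Conditions: H2 (1 atm), Pd/C, EtOAc/MeOH, rt
Reagents that add atoms: none
Why: Hydrogenolysis of the two aryl benzyl ethers over palladium under neutral conditions frees the hydroxyl groups of units A and B without touching the methyl ethers or the naphthalene rings.

Compound list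
1 | naphthalene-1,8-diol | Oc1cccc2cccc(O)c12 | starting material
2 | 8-methoxynaphthalen-1-ol | COc1cccc2cccc(O)c12 | intermediate
3 | 4-bromo-8-methoxynaphthalen-1-ol | COc1cccc2c(Br)ccc(O)c12 | intermediate
4 | 4-bromo-1-hydroxy-8-methoxynaphthalene-2-carbaldehyde | COc1cccc2c(Br)cc(C=O)c(O)c12 | intermediate
5 | 1-(benzyloxy)-4-bromo-8-methoxynaphthalene-2-carbaldehyde | COc1cccc2c(Br)cc(C=O)c(OCc3ccccc3)c12 | intermediate
6 | ethyl propiolate | C#CC(=O)OCC | starting material
7 | ethyl 3-lithiopropiolate (not isolated) | [Li]C#CC(=O)OCC | intermediate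
8 | ethyl 4-[1-(benzyloxy)-4-bromo-8-methoxynaphthalen-2-yl]-4-hydroxybut-2-ynoate, racemic | CCOC(=O)C#CC(O)c1cc(Br)c2cccc(OC)c2c1OCc1ccccc1 | intermediate
9 | ethyl (Z)-4-[1-(benzyloxy)-4-bromo-8-methoxynaphthalen-2-yl]-4-hydroxybut-2-enoate, racemic (not isolated) | CCOC(=O)/C=C\C(O)c1cc(Br)c2cccc(OC)c2c1OCc1ccccc1 | intermediate
10 | 5-[1-(benzyloxy)-4-bromo-8-methoxynaphthalen-2-yl]furan-2(5H)-one, racemic | O=C1C=CC(O1)c1cc(Br)c2cccc(OC)c2c1OCc1ccccc1 | intermediate
11 | {[5-(1-(benzyloxy)-4-bromo-8-methoxynaphthalen-2-yl)furan-2-yl]oxy}tri(propan-2-yl)silane | CC(C)[Si](C(C)C)(C(C)C)Oc1ccc(-c2cc(Br)c3cccc(OC)c3c2OCc2ccccc2)o1 | intermediate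
12 | 3-methoxy-2-(trimethylsilyl)phenyl trifluoromethanesulfonate | COc1cccc(OS(=O)(=O)C(F)(F)F)c1[Si](C)(C)C | starting material
13 | 3-methoxybenzyne (1,2-didehydro-3-methoxybenzene, not isolated) | COC1=CC=CC#C1 | intermediate
14 | 4-[1-(benzyloxy)-4-bromo-8-methoxynaphthalen-2-yl]-8-methoxy-1-(triisopropylsilyloxy)-1,4-epoxy-1,4-dihydronaphthalene, racemic (not isolated) | COc1cccc2c1C1(O[Si](C(C)C)(C(C)C)C(C)C)C=CC2(O1)c1cc(Br)c2cccc(OC)c2c1OCc1ccccc1 | intermediate
15 | 4-[1-(benzyloxy)-4-bromo-8-methoxynaphthalen-2-yl]-4-hydroxy-8-methoxynaphthalen-1(4H)-one, racemic | COc1cccc2c1C(=O)C=CC2(O)c1cc(Br)c2cccc(OC)c2c1OCc1ccccc1 | intermediate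
16 | 4-[1-(benzyloxy)-4-bromo-8-methoxynaphthalen-2-yl]-8-methoxynaphthalen-1-ol | COc1cccc2c(-c3cc(Br)c4cccc(OC)c4c3OCc3ccccc3)ccc(O)c12 | intermediate
17 | 2-bromo-8-methoxynaphthalen-1-ol | COc1cccc2ccc(Br)c(O)c12 | intermediate
18 | 1-(benzyloxy)-2-bromo-8-methoxynaphthalene | COc1cccc2ccc(Br)c(OCc3ccccc3)c12 | intermediate
19 | 2-[1-(benzyloxy)-8-methoxynaphthalen-2-yl]-4,4,5,5-tetramethyl-1,3,2-dioxaborolane | COc1cccc2ccc(B3OC(C)(C)C(C)(C)O3)c(OCc3ccccc3)c12 | intermediate
20 | 4-{1-(benzyloxy)-4-[1-(benzyloxy)-8-methoxynaphthalen-2-yl]-8-methoxynaphthalen-2-yl}-8-methoxynaphthalen-1-ol | COc1cccc2ccc(-c3cc(-c4ccc(O)c5c(OC)cccc45)c(OCc4ccccc4)c4c(OC)cccc34)c(OCc3ccccc3)c12 | intermediate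
21 | 2-(4-hydroxy-5-methoxynaphthalen-1-yl)-4-(1-hydroxy-8-methoxynaphthalen-2-yl)-8-methoxynaphthalen-1-ol | COc1cccc2ccc(-c3cc(-c4ccc(O)c5c(OC)cccc45)c(O)c4c(OC)cccc34)c(O)c12 | target

Total step count: 14. Longest linear sequence: 11 steps (steps 1–9, 13 and 14). Steps 10–12 form the side branch to unit A.

Steps most likely to fail

Step 8. Fluoride may strip the silyl group from the furan before the aryne is captured, so that the butenolide anion is arylated instead of undergoing cycloaddition. The hindered diene may also react sluggishly or with eroded orientation. The fallback makes the quinol by carbonyl addition instead of cycloaddition. It sets out from 3 (and 2) and returns at 15.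
- NIS in MeCN iodinates the last activated position of 3 to give 4-bromo-2-iodo-8-methoxynaphthalen-1-ol F1.
- BnBr/K2CO3 in DMF gives 1-(benzyloxy)-4-bromo-2-iodo-8-methoxynaphthalene F2.
- In parallel, 2 is oxidised with PhI(OAc)2 in aqueous MeCN to 5-methoxynaphthalene-1,4-dione F3.
- Selective iodine–magnesium exchange of F2 with iPrMgCl·LiCl in THF at −40 °C gives [1-(benzyloxy)-4-bromo-8-methoxynaphthalen-2-yl]magnesium chloride F4.
- In the presence of LaCl3·2LiCl at −78 °C, F4 should add 1,2 to the C1 carbonyl of F3. This is the carbonyl that is neither conjugated with nor shielded by the peri methoxy group, and the addition gives 15.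

Step 10. The internal hydrogen bond to the peri methoxy group may weaken the contact between the hydroxyl and the N-bromoamine. Para attack and double bromination would then compete with ortho delivery. The fallback replaces electrophilic substitution by directed ortho-metalation. It sets out from 2 and returns at 17.
- MOMCl/iPr2NEt in CH2Cl2 gives 1-methoxy-8-(methoxymethoxy)naphthalene F5.
- n-BuLi/TMEDA in Et2O at 0 °C lithiates next to the acetal oxygen, the stronger director, to give [8-methoxy-1-(methoxymethoxy)naphthalen-2-yl]lithium F6.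
- BrCH2CH2Br at −78 °C gives 2-bromo-8-methoxy-1-(methoxymethoxy)naphthalene F7.
- HCl in MeOH at 40 °C removes the acetal to give 17.

Step 13. Protodeboronation of the electron-rich ortho-alkoxy boronate may outrun transmetalation at the hindered palladium centre. The unprotected naphtholate may also suffer oxidation at elevated temperature. The fallback masks the hydroxyl, reverses the polarity and changes the nucleophile to zinc. It sets out from 16 and 18 and returns at 21.
- BnBr/K2CO3 converts 16 into 1-(benzyloxy)-2-[4-(benzyloxy)-5-methoxynaphthalen-1-yl]-4-bromo-8-methoxynaphthalene F8.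
- n-BuLi in THF at −78 °C gives {4-(benzyloxy)-3-[4-(benzyloxy)-5-methoxynaphthalen-1-yl]-5-methoxynaphthalen-1-yl}lithium F9.
- ZnCl2 gives {4-(benzyloxy)-3-[4-(benzyloxy)-5-methoxynaphthalen-1-yl]-5-methoxynaphthalen-1-yl}zinc chloride F10.
- Negishi coupling of F10 with 18 (Pd(OAc)2, SPhos, THF, 60 °C) gives the tri-O-benzyl ether of 21, 1-(benzyloxy)-2-[4-(benzyloxy)-5-methoxynaphthalen-1-yl]-4-[1-(benzyloxy)-8-methoxynaphthalen-2-yl]-8-methoxynaphthalene F11.
- Hydrogenolysis over Pd/C gives 21.

Further compounds
F1 | step 8 | 4-bromo-2-iodo-8-methoxynaphthalen-1-ol | COc1cccc2c(Br)cc(I)c(O)c12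
F2 | step 8 | 1-(benzyloxy)-4-bromo-2-iodo-8-methoxynaphthalene | COc1cccc2c(Br)cc(I)c(OCc3ccccc3)c12
F3 | step 8 | 5-methoxynaphthalene-1,4-dione | COc1cccc2C(=O)C=CC(=O)c12
F4 | step 8 | [1-(benzyloxy)-4-bromo-8-methoxynaphthalen-2-yl]magnesium chloride | COc1cccc2c(Br)cc([Mg]Cl)c(OCc3ccccc3)c12
F5 | step 10 | 1-methoxy-8-(methoxymethoxy)naphthalene | COCOc1cccc2cccc(OC)c12
F6 | step 10 | [8-methoxy-1-(methoxymethoxy)naphthalen-2-yl]lithium | COCOc1c([Li])ccc2cccc(OC)c12
F7 | step 10 | 2-bromo-8-methoxy-1-(methoxymethoxy)naphthalene | COCOc1c(Br)ccc2cccc(OC)c12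
F8 | step 13 | 1-(benzyloxy)-2-[4-(benzyloxy)-5-methoxynaphthalen-1-yl]-4-bromo-8-methoxynaphthalene | COc1cccc2c(-c3cc(Br)c4cccc(OC)c4c3OCc3ccccc3)ccc(OCc3ccccc3)c12
F9 | step 13 | {4-(benzyloxy)-3-[4-(benzyloxy)-5-methoxynaphthalen-1-yl]-5-methoxynaphthalen-1-yl}lithium | COc1cccc2c(-c3cc([Li])c4cccc(OC)c4c3OCc3ccccc3)ccc(OCc3ccccc3)c12
F10 | step 13 | {4-(benzyloxy)-3-[4-(benzyloxy)-5-methoxynaphthalen-1-yl]-5-methoxynaphthalen-1-yl}zinc chloride | COc1cccc2c(-c3cc([Zn]Cl)c4cccc(OC)c4c3OCc3ccccc3)ccc(OCc3ccccc3)c12
F11 | step 13 | 1-(benzyloxy)-2-[4-(benzyloxy)-5-methoxynaphthalen-1-yl]-4-[1-(benzyloxy)-8-methoxynaphthalen-2-yl]-8-methoxynaphthalene | COc1cccc2ccc(-c3cc(-c4ccc(OCc5ccccc5)c5c(OC)cccc45)c(OCc4ccccc4)c4c(OC)cccc34)c(OCc3ccccc3)c12
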